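Assumption: C2'' of the C8 side chain is read from the SMILES of the target as R (priorities OH > isopropenyl > CH2Ar > H). The connectivities of acid 9 and chromone 13 were checked atom by atom against the ring numbering and need no correction. The chiral ligand of step 10 is defined by the aldehyde face it must address (Si), since its sense of induction on this substrate has to be confirmed on a model.

Structural features

The target is an isoflavone: a benzene ring A fused through C4a–C8a to a pyran-4-one ring C, with a 4-hydroxyphenyl ring B on C3. Ring A is fully substituted and carries, in sequence, a methoxy group on C5, a 3-methylbut-2-enyl (prenyl) group on C6, a free hydroxyl on C7 and a (2R)-2-hydroxy-3-methylbut-3-enyl chain on C8; C8a bears O1 and C4a bears the C4 carbonyl. The single stereocentre, C2'' of the C8 chain, is a secondary allylic and homobenzylic carbinol with no neighbouring stereocentre, so its configuration must come from a reagent or catalyst. The fragile elements are the prenyl group and the allylic alcohol on either side of the C7 hydroxyl (acid closes chroman or dihydrofuran rings and ionises the allylic alcohol), the pyranone (strong alkoxide or hydroxide opens it at C2), and the need to keep one ring-A oxygen methylated while two phenols end up free. The real difficulty is the hexasubstituted ring A, above all telling C6 from C8 and the three ring-A oxygens from one another, together with the isolated carbinol centre. The key step uses two facts: C4 is a carbonyl carbon on C4a flanked by the C5 methoxy oxygen and by O1 on C8a, a 2,6-dioxygenated benzoyl unit that ionises to an acylium ion; and O1–C2=C3 is an aryl enol ether whose nucleophilic carbon C3 lies within reach of C4.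

Logic of the disconnections

23 to 22. The acyl–oxygen bond on the ring B oxygen is cut first. Ring B needs an electron-withdrawing mask during the cationic ring closure, and it must come off without acid. This reduces two free phenols to one. The forward step must cleave an aryl ester without opening the pyranone at C2 or disturbing the prenyl/hydroxyl pair.

22 to 21. The C6–C1 bond of the prenyl group is cut and reconnected as an O7–C(tertiary) bond ([3,3] retron). C6 is the only free ring-A position and O7 delivers the group intramolecularly, so C- versus O-alkylation is not an issue. The forward step must run at low temperature without acid; C8 is blocked, so the shift can only end at C6.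

21 to 20. No skeletal bond is cut; the vinyl terminus of the O7 ether is traced back to an ethynyl group. An alkyne survives the alkene cleavage that a vinyl group would not, so one ether serves both as O7 protection and as the latent tertiary allyl group. The forward step must stop at the alkene and spare the isopropenyl group.

20 to 18 and 19. The C2''–C3'' bond is cut. This joins the carbinol carbon to its alkenyl substituent and creates the stereocentre and a C–C bond in one operation. The chain is reduced to a two-carbon aldehyde and a three-carbon alkenyl halide. The forward step must be a non-basic alkenyl transfer to the Si face of an enolisable aldehyde.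

18 to 16 (through 17). The C2'' carbonyl is traced back to the C2''=C3'' bond of a C8 allyl group, which is the group a sigmatropic shift can deliver to C8. The forward cleavage must be selective for the monosubstituted alkene over the alkyne, and O7 must be capped or the aldehyde would close a lactol.

16 to 14 and 15. The O7–C(tertiary propargyl) bond is cut, which exposes the phenol formed by the preceding rearrangement. The forward step must be a mild etherification of a hindered phenol with a tertiary electrophile.

14 to 13. The C8–C1'' bond is cut and reconnected as O7–allyl ([3,3] retron). The C8 substituent is thus traced back to the allyl ether that has protected this oxygen from the start. The forward step depends on the inherent preference of 5-alkoxy-7-allyloxychromones for C8 over C6 and on the acetate surviving the heat.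

13 to 9 (through 10, 11 and 12). The C3–C4 bond is cut. The cut sits at a carbonyl carbon between two ortho oxygens, the best place to generate an acylium ion, and its partner is the nucleophilic carbon of an enol ether. Ring C opens to an acyclic aryl alkenyl ether, with O1–C2 already made and the 5-methoxy/7-alkoxy pattern fixed before the ring exists. The forward step must attack through C3 and not C2, and must be acid-free because the enol ether is acid-labile; for the same reason 9 is made immediately before use and activated under neutral conditions.

9 to 8. The C4 oxidation level is lowered from acid to aldehyde. An aldehyde tolerates the copper coupling and avoids carrying a decarboxylation-prone trioxygenated benzoic acid. The forward oxidation must spare the enol ether, the allyl group and the electron-rich ring.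

8 to 7 and 3. The O1–C2 bond is cut. This splits the molecule convergently into ring A and the C2–C3–ring B unit, with the E geometry supplied by the boron partner. The forward step must couple a hindered, hydrogen-bonded phenol under mild oxidative conditions.

3 to 1 and 2. The C2=C3 alkene is cut (metathesis retron), leading to two commercial alkenes. The forward step must be E-selective.

7 to 6 to 4 and 5. The O–CH3 and O–allyl bonds are cut. The three hydroxyls of 4 are told apart by acidity and hydrogen bonding, and each forward alkylation must stop at the mono stage.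

Other disconnections considered

Alternative 1: The cut is the C2''–O bond. The carbinol is traced back to an oxirane across C2''–C3'' of an (E)-4-hydroxy-3-methylbut-2-enyl chain on C8, that is, to allylic alcohol A1, which already contains the whole isoflavone with silyl ethers on O7 and on the ring B oxygen.
- Forward step: Ti(OiPr)4, D-(−)-diisopropyl tartrate and tert-butyl hydroperoxide would convert A1 into the (2R,3R)-epoxy alcohol A2. Turning the primary hydroxyl of A2 into a halide and opening the ring reductively with zinc would shift the double bond to C3''–C4'' and free the C2'' hydroxyl without touching the C2''–O bond. A2 therefore maps onto the R configuration of 23 after desilylation.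
- In favour: induction is reagent-controlled and predictable in sense and level for (E)-trisubstituted allylic alcohols. Hydroxyl direction leaves the equally electron-rich C6 prenyl alkene alone, and no enolisable aldehyde is involved.
- Against: it does not address ring A or the isoflavone core. A1 needs the hydroxymethyl terminus on the C8 chain only; allylic oxidation of a prenyl group would not tell the C6 and C8 chains apart, so chain extension by olefination and a reduction that spares the pyranone carbonyl would be required. An oxirane next to O7 is exposed to intramolecular opening if the silyl ether migrates or is lost.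
- Comparison: on structure, the plans differ only in the side chain. The chosen plan sets C2'' while forming C2''–C3''; the alternative transfers oxygen to a preformed five-carbon chain. On mechanism, the alternative is the better one: its stereocontrol is more predictable than the ligand-controlled alkenylchromium addition of step 10. On step economy, the chosen plan is shorter by about three operations. The alternative is best seen as a reserve for the stereocentre.

Alternative 2: The cut runs through ring A at C7–C8, C4a–C8a and C6–C7. This leaves cyclobutenone A3 (C4a, C5, C6 and C7 with the methoxy and prenyl groups) and siloxyalkyne A4 (C8 and C8a with a two-carbon stub of the C8 chain and the future O1).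
- Forward step: heating A3 with A4 in toluene would open A3, join the partners by ketene–alkyne [2+2] cycloaddition (C7–C8 and C4a–C8a, regiochemistry set by the polarised ynol ether), open the new four-membered ring, close C6–C7 by 6π-electrocyclisation and tautomerise to phenol A5.
- In favour: every ring-A substituent is placed in one step by polarity, not by site selectivity. The prenyl group is present from the start, the three oxygens emerge differentiated, and C4a is the only free position.
- Against: A3 and A4 are not commercial and each needs a multi-step preparation. The thermal cascade must tolerate a pendant prenyl alkene that can intercept the ketene. After A5 there remain acylation at C4a (a Lewis acid next to a prenyl group and a free phenol invites chroman formation), closure of ring C, elaboration of the two-carbon stub and the same asymmetric alkenylation.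
- Comparison: on structure, the alternative is better for the regiochemical security of ring A, whereas the chosen plan depends on the C8 preference of step 7. On mechanism, the pericyclic cascade has firm precedent while step 6 has none, so the alternative is again better. On step economy, the chosen plan is far shorter, since ring A with its three oxygens is bought and the alternative would approach twenty steps. The stereocentre is unsolved in both, so they are equal there.

Alternative 3: The cut opens ring C at C4–C4a and O1–C2 and also breaks the aryl–oxygen bond C8a–O1. This gives silylaryl triflate A6, the precursor of aryne A7 across C4a–C8a, and 3-methoxy-2-arylacrylic acid A8.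
- Forward step: CsF would convert A6 into A7. The carboxylate of A8 would add at C8a, remote from the methoxy group; the C4a anion would attack the acyl carbon (C4–C4a, acyl shift from oxygen to carbon); and the released C8a phenoxide would displace methoxide at C2 by addition–elimination to give A9.
- In favour: one flask at ambient temperature joins ring A to the ring B fragment and closes ring C. The regiochemistry follows the polarisation of the aryne by the methoxy group. A9 has the skeleton of 13 and could enter the route at step 7.
- Against: A6 needs four to five steps of regiocontrolled halogenation, silylation and triflation, whereas 4 is bought. Protonation of the C4a anion by the acid proton competes with acyl transfer. The methoxymethyl ether on ring B needs acid for removal, a hazard for the prenyl/hydroxyl pair and the allylic alcohol.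
- Comparison: on structure, both plans close ring C late from a ring A piece and a C2–C3–ring B piece; the alternative forms three bonds in one step, which is better than the two steps (4 and 6) plus an oxidation of the chosen plan. On mechanism, aryne insertion into carboxylic acid C–O bonds is established chemistry, so the alternative is better precedented than step 6. On step economy, the two are roughly equal, because the steps saved in the cascade are spent on A6 and A8.

Key step: step 6

Step 1
Reactants: 1 4-ethenylphenyl acetate (4-acetoxystyrene); 2 2-ethenyl-4,4,5,5-tetramethyl-1,3,2-dioxaborolane (vinylboronic acid pinacol ester)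
Product: 3 4-[(E)-2-(4,4,5,5-tetramethyl-1,3,2-dioxaborolan-2-yl)ethenyl]phenyl acetate
Conditions: 2 (1.5 equiv), second-generation Grubbs catalyst RuCl2(=CHPh)(H2IMes)(PCy3) (3 mol %), CH2Cl2, 40 °C
Reagents that add atoms: none
Why: Olefin cross-metathesis of a styrene with a vinylboronate; the bulky boronate homodimerises slowly, so the cross product should dominate, and thermodynamic control should give the E alkene, with the acetate inert.

Step 2
Reactants: 4 2,4,6-trihydroxybenzaldehyde; 5 3-bromoprop-1-ene (allyl bromide)
Product: 6 2,6-dihydroxy-4-(prop-2-enyloxy)benzaldehyde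
Conditions: 5 (1.0 equiv), K2CO3 (1.0 equiv), DMF, 0 °C to rt
Reagents that add atoms: none
Why: Williamson etherification; the 4-hydroxyl is the most acidic (para to the formyl group) and the only one not hydrogen-bonded to it, so one equivalent of base and bromide should alkylate it preferentially.

Step 3
Reactants: 6 2,6-dihydroxy-4-(prop-2-enyloxy)benzaldehyde
Product: 7 2-hydroxy-6-methoxy-4-(prop-2-enyloxy)benzaldehyde
Conditions: MeI (1.1 equiv), K2CO3 (1.1 equiv), acetone, rt
Reagents that add atoms: iodomethane, CI
Why: Williamson methylation; once one ortho hydroxyl is methylated the other is locked in a strong hydrogen bond to the aldehyde and is far less nucleophilic, which should stop the reaction at the mono ether.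

Step 4
Reactants: 7 2-hydroxy-6-methoxy-4-(prop-2-enyloxy)benzaldehyde; 3 4-[(E)-2-(4,4,5,5-tetramethyl-1,3,2-dioxaborolan-2-yl)ethenyl]phenyl acetate
Product: 8 2-{(E)-2-[4-(acetyloxy)phenyl]ethenoxy}-6-methoxy-4-(prop-2-enyloxy)benzaldehyde
Conditions: 3 (1.5 equiv), Cu(OAc)2 (1.5 equiv), pyridine (3 equiv), B(OH)3 (2 equiv), 4 Å molecular sieves, MeCN, dry air, 50 °C
Reagents that add atoms: none
Why: Chan–Lam oxidative C–O coupling; transmetalation of the alkenylboronate to divalent copper and reductive elimination from a trivalent copper phenoxide should form O1–C2 with retention of the E geometry, boric acid takes up the pinacol that slows boronic esters, and the mild base leaves aldehyde, acetate and allyl ether untouched.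

Step 5
Reactants: 8 2-{(E)-2-[4-(acetyloxy)phenyl]ethenoxy}-6-methoxy-4-(prop-2-enyloxy)benzaldehyde
Product: 9 2-{(E)-2-[4-(acetyloxy)phenyl]ethenoxy}-6-methoxy-4-(prop-2-enyloxy)benzoic acid
Conditions: NaClO2, NaH2PO4, 2-methylbut-2-ene (large excess), t-BuOH/THF/H2O, 0 °C to rt
Reagents that add atoms: sodium chlorite, [Na+].[O-]Cl=O
Why: Pinnick oxidation; chlorous acid adds to the aldehyde and fragments to the acid, and the excess alkene should remove HOCl before it can chlorinate the electron-rich ring, the enol ether or the allyl group; 9 is used at once because trioxygenated benzoic acids decarboxylate when kept with acid.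

Step 6
Reactants: 9 2-{(E)-2-[4-(acetyloxy)phenyl]ethenoxy}-6-methoxy-4-(prop-2-enyloxy)benzoic acid
Product: 13 4-[5-methoxy-4-oxo-7-(prop-2-enyloxy)chromen-3-yl]phenyl acetate, via the acyl chloride 10 (not isolated), via the acylium triflate 11 (not isolated), via the oxocarbenium triflate 12 (not isolated)
Conditions: 1-chloro-N,N,2-trimethylprop-1-en-1-amine (1.0 equiv), CH2Cl2, 0 °C to rt; then 2,6-di-tert-butyl-4-methylpyridine (2 equiv), AgOTf (1.3 equiv), CH2Cl2, −40 °C to rt
Reagents that add atoms: none
Why: Proposed new method: the α-chloroenamine converts 9 into acyl chloride 10 without liberating HCl, and chloride abstraction by AgOTf should give acylium ion 11, whose formation is eased by the two ortho oxygens (the C5 methoxy group and O1), which twist the acyl group out of conjugation and stabilise the cation, and by the para allyloxy group. The enol ether, polarised by O1 towards C3, attacks the acylium carbon to form C3–C4 and oxocarbenium ion 12, and loss of the C3 proton to the hindered pyridine gives the aromatic pyranone 13. Ring C closes in a 6-endo-trig mode with respect to the C2=C3 bond, the acylium carbon being captured exo to its own C–O multiple bond. The closest known reaction types are the cationic cyclodehydration of 2-aryloxybenzoic acids to xanthones and the C-acylation of enol ethers at their β-carbon by acyl chlorides; the proposed closure merges the two in an intramolecular setting. No stereocentre is formed, because C3 is tetrahedral only in 12. The selectivity needed is attack through C3 and not through C2, which would close a five-membered benzofuranone through a benzylic cation; the oxygen lone pair favours the oxocarbenium pathway and the acetoxy group keeps ring B too electron-poor to support the alternative cation. The E geometry set in step 1 places hydrogen, not aryl, cis to O1 on C3, so the conformer that brings C3 to C4 is unstrained. The base removes triflic acid before it can protonate the enol ether, one equivalent of chloroenamine leaves no keteniminium electrophile behind, and the allyl ether and the aryl acetate are spectators.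

Step 7
Reactants: 13 4-[5-methoxy-4-oxo-7-(prop-2-enyloxy)chromen-3-yl]phenyl acetate
Product: 14 4-[7-hydroxy-5-methoxy-4-oxo-8-(prop-2-enyl)chromen-3-yl]phenyl acetate
Conditions: 1,2-dichlorobenzene, 190 °C, sealed tube
Reagents that add atoms: none
Why: Aromatic Claisen rearrangement, a [3,3]-sigmatropic shift followed by tautomerisation; in 5-alkoxy-7-allyloxychromones the C7–C8 bond has the higher double-bond character and C6 is crowded by the methoxy group, so migration to C8 is expected, and the neutral, non-nucleophilic solvent should limit acetyl transfer.

Step 8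
Reactants: 14 4-[7-hydroxy-5-methoxy-4-oxo-8-(prop-2-enyl)chromen-3-yl]phenyl acetate; 15 3-chloro-3-methylbut-1-yne
Product: 16 4-[5-methoxy-7-(2-methylbut-3-yn-2-yloxy)-4-oxo-8-(prop-2-enyl)chromen-3-yl]phenyl acetate
Conditions: 15 (1.5 equiv), DBU, CuCl2·2H2O (1 mol %), MeCN, 0 °C
Reagents that add atoms: none
Why: Copper-catalysed propargylic etherification of a phenol with a tertiary propargylic chloride; the ether caps the 7-hydroxyl, which would otherwise close a lactol and then a furan with the aldehyde of step 9, and it is the latent 1,1-dimethylallyl group needed in step 12.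

Step 9
Reactants: 16 4-[5-methoxy-7-(2-methylbut-3-yn-2-yloxy)-4-oxo-8-(prop-2-enyl)chromen-3-yl]phenyl acetate
Product: 18 4-[5-methoxy-7-(2-methylbut-3-yn-2-yloxy)-4-oxo-8-(2-oxoethyl)chromen-3-yl]phenyl acetate, via the vicinal diol 17 (not isolated)
Conditions: OsO4 (2 mol %), NaIO4 (4 equiv), 2,6-lutidine, dioxane/H2O, rt
Reagents that add atoms: osmium tetroxide, O=[Os](=O)(=O)=O; sodium periodate, [Na+].[O-]I(=O)(=O)=O
Why: Lemieux–Johnson oxidation; OsO4 should dihydroxylate the monosubstituted alkene much faster than the terminal alkyne or the electron-poor pyranone double bond, periodate cleaves diol 17 and regenerates the catalyst, and 2,6-lutidine suppresses over-oxidation; 18 is taken on crude because arylacetaldehydes enolise readily.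

Step 10
Reactants: 18 4-[5-methoxy-7-(2-methylbut-3-yn-2-yloxy)-4-oxo-8-(2-oxoethyl)chromen-3-yl]phenyl acetate; 19 2-bromoprop-1-ene
Product: 20 4-{8-[(2R)-2-hydroxy-3-methylbut-3-enyl]-5-methoxy-7-(2-methylbut-3-yn-2-yloxy)-4-oxochromen-3-yl}phenyl acetate
Conditions: 19 (3 equiv), CrCl2 (10 mol %), chiral N-[2-(4-isopropyl-4,5-dihydro-1,3-oxazol-2-yl)aryl]methanesulfonamide ligand (11 mol %, enantiomer for Si-face addition), 1,8-bis(dimethylamino)naphthalene (11 mol %), NiCl2(2,9-dimethyl-1,10-phenanthroline) (2 mol %), Mn, ZrCp2Cl2, LiCl, MeCN, rt
Reagents that add atoms: none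
Why: Catalytic asymmetric Nozaki–Hiyama–Kishi alkenylation; zerovalent nickel activates 19, transmetalation gives a non-basic alkenyl species of trivalent chromium held by the chiral sulfonamide, and its addition to the Si face of the aldehyde sets C2'' as R. The reagent should not enolise the aldehyde and tolerates the acetate, the pyranone and the alkyne, and ZrCp2Cl2 releases the product from chromium without silylating the aldehyde.

Step 11
Reactants: 20 4-{8-[(2R)-2-hydroxy-3-methylbut-3-enyl]-5-methoxy-7-(2-methylbut-3-yn-2-yloxy)-4-oxochromen-3-yl}phenyl acetate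
Product: 21 4-{8-[(2R)-2-hydroxy-3-methylbut-3-enyl]-5-methoxy-7-(2-methylbut-3-en-2-yloxy)-4-oxochromen-3-yl}phenyl acetate
Conditions: H2 (1 atm), Pd/CaCO3 poisoned with Pb(OAc)2, quinoline, EtOAc, rt
Reagents that add atoms: none
Why: Lindlar semi-hydrogenation; the terminal alkyne binds to the poisoned palladium far more strongly than the 1,1-disubstituted alkene or the pyranone, so reduction should stop at the 1,1-dimethylallyl ether, and the stereocentre is not involved.

Step 12
Reactants: 21 4-{8-[(2R)-2-hydroxy-3-methylbut-3-enyl]-5-methoxy-7-(2-methylbut-3-en-2-yloxy)-4-oxochromen-3-yl}phenyl acetate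
Product: 22 4-{7-hydroxy-8-[(2R)-2-hydroxy-3-methylbut-3-enyl]-5-methoxy-6-(3-methylbut-2-enyl)-4-oxochromen-3-yl}phenyl acetate
Conditions: Eu(fod)3 (10 mol %), CHCl3, 60 °C
Reagents that add atoms: none
Why: Aromatic Claisen rearrangement of a 1,1-dimethylallyl aryl ether, accelerated by the oxophilic lanthanide; the [3,3] shift delivers the allyl unit with allylic inversion as a 3-methylbut-2-enyl group, and because C8 is blocked only the shift to C6 can be completed by tautomerisation. The low temperature should avoid loss of isoprene and cyclisation onto the 7-hydroxyl.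

Step 13
Reactants: 22 4-{7-hydroxy-8-[(2R)-2-hydroxy-3-methylbut-3-enyl]-5-methoxy-6-(3-methylbut-2-enyl)-4-oxochromen-3-yl}phenyl acetate
Product: 23 7-hydroxy-8-[(2R)-2-hydroxy-3-methylbut-3-enyl]-3-(4-hydroxyphenyl)-5-methoxy-6-(3-methylbut-2-enyl)chromen-4-one
Conditions: K2CO3 (0.5 equiv), MeOH, 0 °C to rt; aq. NH4Cl work-up
Reagents that add atoms: none
Why: Base-catalysed methanolysis of the aryl acetate; the acidic 7-hydroxyl is deprotonated first, which shields the pyranone from methoxide attack at C2, and the prenyl group, the allylic alcohol and the stereocentre are untouched, while the neutral work-up avoids acid-induced cyclisation.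

Compound list

1 | 4-ethenylphenyl acetate (4-acetoxystyrene) | C=Cc1ccc(OC(C)=O)cc1 | starting material
2 | 2-ethenyl-4,4,5,5-tetramethyl-1,3,2-dioxaborolane (vinylboronic acid pinacol ester) | C=CB1OC(C)(C)C(C)(C)O1 | starting material
3 | 4-[(E)-2-(4,4,5,5-tetramethyl-1,3,2-dioxaborolan-2-yl)ethenyl]phenyl acetate | CC(=O)Oc1ccc(/C=C/B2OC(C)(C)C(C)(C)O2)cc1 | intermediate
4 | 2,4,6-trihydroxybenzaldehyde | O=Cc1c(O)cc(O)cc1O | starting material
5 | 3-bromoprop-1-ene (allyl bromide) | C=CCBr | starting material
6 | 2,6-dihydroxy-4-(prop-2-enyloxy)benzaldehyde | O=Cc1c(O)cc(OCC=C)cc1O | intermediate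
7 | 2-hydroxy-6-methoxy-4-(prop-2-enyloxy)benzaldehyde | O=Cc1c(O)cc(OCC=C)cc1OC | intermediate
8 | 2-{(E)-2-[4-(acetyloxy)phenyl]ethenoxy}-6-methoxy-4-(prop-2-enyloxy)benzaldehyde | O=Cc1c(OC)cc(OCC=C)cc1O/C=C/c1ccc(OC(C)=O)cc1 | intermediate
9 | 2-{(E)-2-[4-(acetyloxy)phenyl]ethenoxy}-6-methoxy-4-(prop-2-enyloxy)benzoic acid | O=C(O)c1c(OC)cc(OCC=C)cc1O/C=C/c1ccc(OC(C)=O)cc1 | intermediate
10 | 2-{(E)-2-[4-(acetyloxy)phenyl]ethenoxy}-6-methoxy-4-(prop-2-enyloxy)benzoyl chloride (not isolated) | O=C(Cl)c1c(OC)cc(OCC=C)cc1O/C=C/c1ccc(OC(C)=O)cc1 | intermediate
11 | 2-{(E)-2-[4-(acetyloxy)phenyl]ethenoxy}-6-methoxy-4-(prop-2-enyloxy)benzoylium trifluoromethanesulfonate (acylium ion, not isolated) | O=[C+]c1c(OC)cc(OCC=C)cc1O/C=C/c1ccc(OC(C)=O)cc1.[O-]S(=O)(=O)C(F)(F)F | intermediate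
12 | 3-[4-(acetyloxy)phenyl]-5-methoxy-4-oxo-7-(prop-2-enyloxy)-3,4-dihydrochromen-1-ium trifluoromethanesulfonate (oxocarbenium ion at C2, C3 of either configuration, not isolated) | C=CCOc1cc(OC)c2C(=O)C(c3ccc(OC(C)=O)cc3)C=[O+]c2c1.[O-]S(=O)(=O)C(F)(F)F | intermediate
13 | 4-[5-methoxy-4-oxo-7-(prop-2-enyloxy)chromen-3-yl]phenyl acetate | C=CCOc1cc(OC)c2c(=O)c(-c3ccc(OC(C)=O)cc3)coc2c1 | intermediate
14 | 4-[7-hydroxy-5-methoxy-4-oxo-8-(prop-2-enyl)chromen-3-yl]phenyl acetate | C=CCc1c(O)cc(OC)c2c(=O)c(-c3ccc(OC(C)=O)cc3)coc12 | intermediate
15 | 3-chloro-3-methylbut-1-yne | C#CC(C)(C)Cl | starting material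
16 | 4-[5-methoxy-7-(2-methylbut-3-yn-2-yloxy)-4-oxo-8-(prop-2-enyl)chromen-3-yl]phenyl acetate | C=CCc1c(OC(C)(C)C#C)cc(OC)c2c(=O)c(-c3ccc(OC(C)=O)cc3)coc12 | intermediate
17 | 4-[8-(2,3-dihydroxypropyl)-5-methoxy-7-(2-methylbut-3-yn-2-yloxy)-4-oxochromen-3-yl]phenyl acetate (both configurations at the secondary carbinol, not isolated) | OCC(O)Cc1c(OC(C)(C)C#C)cc(OC)c2c(=O)c(-c3ccc(OC(C)=O)cc3)coc12 | intermediate
18 | 4-[5-methoxy-7-(2-methylbut-3-yn-2-yloxy)-4-oxo-8-(2-oxoethyl)chromen-3-yl]phenyl acetate | O=CCc1c(OC(C)(C)C#C)cc(OC)c2c(=O)c(-c3ccc(OC(C)=O)cc3)coc12 | intermediate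
19 | 2-bromoprop-1-ene | C=C(C)Br | starting material
20 | 4-{8-[(2R)-2-hydroxy-3-methylbut-3-enyl]-5-methoxy-7-(2-methylbut-3-yn-2-yloxy)-4-oxochromen-3-yl}phenyl acetate | C=C(C)[C@H](O)Cc1c(OC(C)(C)C#C)cc(OC)c2c(=O)c(-c3ccc(OC(C)=O)cc3)coc12 | intermediate
21 | 4-{8-[(2R)-2-hydroxy-3-methylbut-3-enyl]-5-methoxy-7-(2-methylbut-3-en-2-yloxy)-4-oxochromen-3-yl}phenyl acetate | C=C(C)[C@H](O)Cc1c(OC(C)(C)C=C)cc(OC)c2c(=O)c(-c3ccc(OC(C)=O)cc3)coc12 | intermediate
22 | 4-{7-hydroxy-8-[(2R)-2-hydroxy-3-methylbut-3-enyl]-5-methoxy-6-(3-methylbut-2-enyl)-4-oxochromen-3-yl}phenyl acetate | C=C(C)[C@H](O)Cc1c(O)c(CC=C(C)C)c(OC)c2c(=O)c(-c3ccc(OC(C)=O)cc3)coc12 | intermediate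
23 | 7-hydroxy-8-[(2R)-2-hydroxy-3-methylbut-3-enyl]-3-(4-hydroxyphenyl)-5-methoxy-6-(3-methylbut-2-enyl)chromen-4-one | C=C(C)[C@H](O)Cc1c(O)c(CC=C(C)C)c(OC)c2c(=O)c(-c3ccc(O)cc3)coc12 | target

Step count and risk

Total step count: 13. Longest linear sequence: 12 steps (steps 2 to 13, from 4 to 23); step 1 is a one-step branch that joins at step 4.

Steps least certain to work:

Step 6 (key step, proposed new method). The most likely failure is diversion of the cationic pathway: cleavage of the enol ether if acid is not fully buffered, closure through C2, or intermolecular acylation. The cause is that the doubly oxygen-stabilised acylium ion is long-lived while the aryl enol ether is only a moderate nucleophile. The fallback uses known iodochromone chemistry, sets out from 7 and returns at 13: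
- addition of MeMgBr (excess, THF, 0 °C) to give 2-(1-hydroxyethyl)-3-methoxy-5-(prop-2-enyloxy)phenol F1;
- oxidation with MnO2 to 1-[2-hydroxy-6-methoxy-4-(prop-2-enyloxy)phenyl]ethanone F2;
- condensation with N,N-dimethylformamide dimethyl acetal to (E)-3-(dimethylamino)-1-[2-hydroxy-6-methoxy-4-(prop-2-enyloxy)phenyl]prop-2-en-1-one F3;
- iodine-induced cyclisation to 3-iodo-5-methoxy-7-(prop-2-enyloxy)chromen-4-one F4;
- Suzuki coupling with (4-hydroxyphenyl)boronic acid (PdCl2(dppf), K2CO3, dioxane/H2O) to 3-(4-hydroxyphenyl)-5-methoxy-7-(prop-2-enyloxy)chromen-4-one F5;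
- acetylation (Ac2O, pyridine) to 13.

Step 4. The most likely failure is slow transmetalation of the pinacol boronate combined with the low nucleophilicity of the hindered, hydrogen-bonded phenol, so that oxidative homocoupling and protodeboronation of the boron partner outrun C–O bond formation. The fallback reverses the polarity of the alkenyl partner, sets out from 7 and returns at 8: Ullmann-type vinylation with 4-[(E)-2-iodoethenyl]phenyl acetate F6 (from commercial 4-formylphenyl acetate by Takai olefination with CHI3 and CrCl2) using CuI, N,N-dimethylglycine and K3PO4 in dioxane at 80 °C, with retention of the alkene geometry.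

Step 5. The most likely failure is electrophilic chlorination of the trioxygenated ring or of the enol ether by HOCl, or acid-promoted hydrolysis of the enol ether in the pH 4 buffer, because both are very electron-rich. The fallback is a chlorine-free basic oxidation, sets out from 8 and returns at 9: Ag2O (from AgNO3 and NaOH) in aqueous ethanol oxidises the aldehyde and also cleaves the acetate, giving 2-[(E)-2-(4-hydroxyphenyl)ethenoxy]-6-methoxy-4-(prop-2-enyloxy)benzoic acid F7; the phenol is then re-acetylated with Ac2O in cold aqueous NaOH to give 9.

Step 7. The most likely failure is incomplete regioselectivity (partial migration to C6) and acetyl transfer from the ring B acetate to the new 7-phenol at 190 °C. The fallback replaces the sigmatropic shift by a halogenation and cross-coupling sequence, sets out from 13 and returns at 14: deallylation with Pd(PPh3)4 and PhSiH3 to 4-(7-hydroxy-5-methoxy-4-oxochromen-3-yl)phenyl acetate F8, iodination with N-iodosuccinimide at the activated C8 position to 4-(7-hydroxy-8-iodo-5-methoxy-4-oxochromen-3-yl)phenyl acetate F9, and Stille coupling with Bu3SnCH2CH=CH2 (Pd(PPh3)4, DMF) to 14.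

Step 10. The most likely failure is poor facial selectivity or self-condensation of the enolisable arylacetaldehyde, and possible interference of the terminal alkyne with the nickel co-catalyst. The fallback separates C–C bond formation from stereocontrol, sets out from 18 and returns at 20: ligand-free Nozaki–Hiyama–Kishi coupling with 19 (CrCl2, catalytic NiCl2, DMF) to racemic 4-[8-(2-hydroxy-3-methylbut-3-enyl)-5-methoxy-7-(2-methylbut-3-yn-2-yloxy)-4-oxochromen-3-yl]phenyl acetate F10; oxidation with Dess–Martin periodinane to 4-[5-methoxy-8-(3-methyl-2-oxobut-3-enyl)-7-(2-methylbut-3-yn-2-yloxy)-4-oxochromen-3-yl]phenyl acetate F11; and Corey–Bakshi–Shibata reduction with the (S)-2-methyl-oxazaborolidine and catecholborane at −78 °C, where the isopropenyl group should act as the large substituent and give the R alcohol 20.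

Further compounds

F1 | step 6 | 2-(1-hydroxyethyl)-3-methoxy-5-(prop-2-enyloxy)phenol (racemic) | CC(O)c1c(O)cc(OCC=C)cc1OC
F2 | step 6 | 1-[2-hydroxy-6-methoxy-4-(prop-2-enyloxy)phenyl]ethanone | CC(=O)c1c(O)cc(OCC=C)cc1OC
F3 | step 6 | (E)-3-(dimethylamino)-1-[2-hydroxy-6-methoxy-4-(prop-2-enyloxy)phenyl]prop-2-en-1-one | CN(C)/C=C/C(=O)c1c(O)cc(OCC=C)cc1OC
F4 | step 6 | 3-iodo-5-methoxy-7-(prop-2-enyloxy)chromen-4-one | C=CCOc1cc(OC)c2c(=O)c(I)coc2c1
F5 | step 6 | 3-(4-hydroxyphenyl)-5-methoxy-7-(prop-2-enyloxy)chromen-4-one | C=CCOc1cc(OC)c2c(=O)c(-c3ccc(O)cc3)coc2c1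
F6 | step 4 | 4-[(E)-2-iodoethenyl]phenyl acetate | CC(=O)Oc1ccc(/C=C/I)cc1
F7 | step 5 | 2-[(E)-2-(4-hydroxyphenyl)ethenoxy]-6-methoxy-4-(prop-2-enyloxy)benzoic acid | O=C(O)c1c(OC)cc(OCC=C)cc1O/C=C/c1ccc(O)cc1
F8 | step 7 | 4-(7-hydroxy-5-methoxy-4-oxochromen-3-yl)phenyl acetate | CC(=O)Oc1ccc(-c2coc3cc(O)cc(OC)c3c2=O)cc1
F9 | step 7 | 4-(7-hydroxy-8-iodo-5-methoxy-4-oxochromen-3-yl)phenyl acetate | CC(=O)Oc1ccc(-c2coc3c(I)c(O)cc(OC)c3c2=O)cc1
F10 | step 10 | 4-[8-(2-hydroxy-3-methylbut-3-enyl)-5-methoxy-7-(2-methylbut-3-yn-2-yloxy)-4-oxochromen-3-yl]phenyl acetate (racemic) | C=C(C)C(O)Cc1c(OC(C)(C)C#C)cc(OC)c2c(=O)c(-c3ccc(OC(C)=O)cc3)coc12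
F11 | step 10 | 4-[5-methoxy-8-(3-methyl-2-oxobut-3-enyl)-7-(2-methylbut-3-yn-2-yloxy)-4-oxochromen-3-yl]phenyl acetate | C=C(C)C(=O)Cc1c(OC(C)(C)C#C)cc(OC)c2c(=O)c(-c3ccc(OC(C)=O)cc3)coc12
A1 | alternative 1 | 7-(tert-butyldimethylsilyloxy)-8-[(E)-4-hydroxy-3-methylbut-2-enyl]-5-methoxy-6-(3-methylbut-2-enyl)-3-[4-(triisopropylsilyloxy)phenyl]chromen-4-one | OC/C(C)=C/Cc1c(O[Si](C)(C)C(C)(C)C)c(CC=C(C)C)c(OC)c2c(=O)c(-c3ccc(O[Si](C(C)C)(C(C)C)C(C)C)cc3)coc12
A2 | alternative 1 | 7-(tert-butyldimethylsilyloxy)-8-{[(2R,3R)-3-(hydroxymethyl)-3-methyloxiran-2-yl]methyl}-5-methoxy-6-(3-methylbut-2-enyl)-3-[4-(triisopropylsilyloxy)phenyl]chromen-4-one | OC[C@@]1(C)O[C@@H]1Cc1c(O[Si](C)(C)C(C)(C)C)c(CC=C(C)C)c(OC)c2c(=O)c(-c3ccc(O[Si](C(C)C)(C(C)C)C(C)C)cc3)coc12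
A3 | alternative 2 | 3-methoxy-4-(3-methylbut-2-enyl)cyclobut-2-en-1-one | COC1=CC(=O)C1CC=C(C)C
A4 | alternative 2 | tert-butyl(dimethyl){[4-(triisopropylsilyloxy)but-3-yn-1-yl]oxy}silane | CC(C)[Si](C(C)C)(C(C)C)OC#CCCO[Si](C)(C)C(C)(C)C
A5 | alternative 2 | 2-[2-(tert-butyldimethylsilyloxy)ethyl]-5-methoxy-6-(3-methylbut-2-enyl)-3-(triisopropylsilyloxy)phenol | CC(C)=CCc1c(O)c(CCO[Si](C)(C)C(C)(C)C)c(O[Si](C(C)C)(C(C)C)C(C)C)cc1OC
A6 | alternative 3 | 3-methoxy-5-(prop-2-enyloxy)-2-(trimethylsilyl)phenyl trifluoromethanesulfonate | C=CCOc1cc(OC)c([Si](C)(C)C)c(OS(=O)(=O)C(F)(F)F)c1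
A7 | alternative 3 | 3-methoxy-5-(prop-2-enyloxy)benzyne | C=CCOC1=CC#CC(OC)=C1
A8 | alternative 3 | 3-methoxy-2-[4-(methoxymethoxy)phenyl]prop-2-enoic acid | COC=C(C(=O)O)c1ccc(OCOC)cc1
A9 | alternative 3 | 5-methoxy-3-[4-(methoxymethoxy)phenyl]-7-(prop-2-enyloxy)chromen-4-one | C=CCOc1cc(OC)c2c(=O)c(-c3ccc(OCOC)cc3)coc2c1
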